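## The problem

Target 14 is a 2,3-dihydro-1-benzofuran whose benzene ring carries an (E)-propenoic acid at C5 and whose C2 carries a 1-methyl-2-oxyethyl chain, esterified at oxygen with p-coumaric acid. There are two stereocentres, C2 in the ring and C1' in the chain, both S and directly bonded. Because C1' is acyclic, neither centre can direct the other unless both are held in a ring for a time. The ester that joins the two halves rules out late saponification, and the two conjugated (E)-alkenes rule out late hydrogenation and strong nucleophiles. Any intermediate with a carbonyl at the C1' carbon is a β-aryloxy carbonyl compound, so enolisation there can expel O1 and open the dihydrofuran ring. The free phenol and the free acid are competing pronucleophiles in any esterification. The enabling feature is twofold. C5 is para to O1, so the benzene ring with O1 and a C5 oxygen is the hydroquinone of 1,4-benzoquinone (3). C3–C2–C1' with the methyl group and the CH2O carbon are the five carbons of the α-methylbutenolide 1, provided the CH2O carbon is a carboxyl whose oxygen is bonded to C3. That extra C3–O bond is benzylic and can be removed by hydrogenolysis after it has tied C2 and C1' into a cis-fused bicycle.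

## Retrosynthesis

**14 ⇒ 13.** Only the O–C(CH3)3 bond of a tert-butyl ester on the C5 propenoic acid is cut. The acid must be masked because the coumarate is attached by alkylating a carboxylate, and a second free acid would compete. A tert-butyl ester is preferred to a methyl or benzyl ester because its removal needs neither hydroxide, which would cleave the coumarate, nor hydrogen, which would reduce both alkenes. The forward step asks for acidolysis that leaves a primary ester, an aryl alkyl ether and two cinnamate-type alkenes untouched.

**13 ⇒ 11 + 12.** The CH2–O bond of the coumarate ester is cut. Acylating the alcohol with an activated derivative of 12 would require the phenol of 12 to be protected and later freed. Alkylating the carboxylate under Mitsunobu conditions instead uses the acidity gap between acid and phenol, so 12 is used unprotected. Precursor 11 is smaller by nine carbons. The forward reaction must activate a primary, β-branched alcohol without touching C1'.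

**11 ⇒ 9 + 10.** The bond between C5 and the alkene carbon is cut, which is a Heck disconnection. The alternative, a C5 aldehyde followed by olefination, costs one more step. The oxygen that the quinone leaves at C5 becomes the leaving group as its triflate in 9. The forward step must give the (E)-alkene and tolerate a free primary alcohol.

**9 ⇒ 8 ⇒ 7.** These are functional-group changes: the aryl triflate comes from the phenol of 8, and the primary alcohol of 8 from the acid 7. Sulfonylation follows reduction so that the hydride never meets a sulfonate. Sulfonylation must select the phenol over the primary alcohol, and reduction must be non-basic because the α-carbon of 7 is epimerisable and β to O1.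

**7 ⇒ 6.** In the backward direction a bond is added, from the carboxyl oxygen to C3. C3 becomes the benzylic carbinol carbon of a γ-lactone, and C2 and C1' become adjacent members of a cis-fused bicyclic lactone. Compound 6 has three stereocentres instead of two, but they are mutually dependent. The forward reaction is hydrogenolysis of the benzylic C–O bond. It must come before any alkene is introduced, and it erases the C3 centre once that centre has done its work.

**6 ⇒ 2 + 3.** The bonds C3–C3a and O1–C2 are cut (target numbering; C8b–C8a and O4–C3a in the numbering of 6). Cutting O1–C7a instead would require an aryl–oxygen coupling on a preformed acyclic stereodiad. The chosen cut gives two flat, achiral components. The forward reaction is a vinylogous Mukaiyama–Michael addition of furan C5 to the quinone, aromatisation to the silylated hydroquinone 4, and 5-exo oxa-Michael closure to lactone 5.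

- **Enantiocontrol.** The only catalyst-controlled event is face selection at furan C5. Chelating chiral Lewis acids of the metal–bis(oxazoline) type were set aside because they need two donor atoms on the substrate and 3 offers one carbonyl lone pair. A cationic chiral oxazaborolidine is chosen because it holds a quinone carbonyl and the adjacent C–H together.
- **C1' configuration.** Kinetic protonation at the future C1' cannot be relied on, so that centre is set by equilibration to the convex-face methyl epimer.

**2 ⇒ 1.** The O–Si bond is cut. Silylation of butenolide 1 with γ-deprotonation gives the aromatic silyloxyfuran 2.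

## Roads not taken

**Alternative 1:** The benzene ring is cut at C3a–C7a, C4–C5 and C6–C7. In the forward direction the (2S,3S)-configured ynol ether diyne A1 and the alkyne acetal A2 undergo a crossed (2+2+2) cyclotrimerisation on a ruthenium or rhodium catalyst. This closes the benzene and dihydrofuran rings together and gives the C7-silylated C5 acetal A3.
- Merits: both stereocentres are set in an open chain by conventional methods before the key step, so absolute configuration does not depend on an untested catalyst. C5 arrives as a masked aldehyde, so no triflation or Heck reaction is needed.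
- Weak points: the silyl-capped ynol ether in A1 must be built on a secondary alcohol that already carries both centres, and it is acid-sensitive. Placement of the acetal at C5 and not C6 depends only on the steric bias of the silyl group. A2 can trimerise with itself. Protodesilylation, acetal hydrolysis, olefination, desilylation of the alcohol and esterification still follow.
- Comparison: in security of absolute stereochemistry this road is better. Against that, the chosen plan needs eight steps from four purchasable compounds, makes the ring and both permanent centres in one operation, and has a resolution fallback at the same disconnection.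

**Alternative 2:** The C2–C3 bond is cut. The aryl aldehyde N-tosylhydrazone A4 carries the (R)-3-silyloxy-2-methylpropyl chain on the ortho ether oxygen and bromine para to that oxygen. With base and a chiral porphyrin complex of divalent cobalt it gives a carbene radical at C3. This abstracts hydrogen from the O–CH2 carbon and recombines to close the ring as the 5-bromo-dihydrobenzofuran A5.
- Merits: C1' comes from the chiral pool. The aryl bromide is a direct Heck handle, which is better than the phenol-to-triflate detour of the chosen plan. The step count is comparable.
- Weak points: C2 is created next to an existing centre, so catalyst and substrate may be matched or mismatched. The radical can also reach the tertiary C1'–H by 1,6-transfer, which would give a chroman and destroy C1'. The hydrogen to be abstracted sits on an ether CH2 with no aryl or alkenyl stabilisation. The chiral porphyrin ligand is itself a multistep preparation.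
- Comparison: this road has the more secure C1' and the better C5 handle. The chosen plan derives both centres from a single event, locks them by ring fusion and equilibration, and uses a catalyst assembled in the flask from purchasable parts.

**Alternative 3:** The O1–C7a bond is formed by ring contraction. The 3-substituted isochroman-1-one A6 would be treated with a zerovalent nickel catalyst carrying a chelating bisphosphine. Nickel inserts into the acyl–oxygen bond, the carbonyl group is extruded, and aryl–oxygen reductive elimination gives the dihydrobenzofuran A7.
- Merits: lactones such as A6 can be made with full stereocontrol by standard chemistry, so the stereochemistry does not depend on the key step.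
- Weak points: insertion into an alkyl ester acyl–oxygen bond is much harder than into the aryl esters for which decarbonylative coupling is established. Reductive elimination of an alkyl aryl ether from divalent nickel is slow. The nickel alkoxide has a β-hydrogen at C2, whose elimination would destroy that centre. A7 has no C5 substituent, so bromination and then the Heck sequence must still follow.
- Comparison: the stereochemistry is more secure here. The key step is further from precedent than that of the chosen plan, which at least has a racemic counterpart, and no known-chemistry fallback exists at the same cut.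

Key step: step 2

Assumption: the sense of induction in step 2 cannot be assigned with confidence in advance; the catalyst from (S)-α,α-diphenylprolinol is written, and its mirror image is used instead if the antipode of 6 is what forms.

## Route

Step 1
Reactants: 1 3-methylfuran-2(5H)-one
Product: 2 3-methyl-2-(trimethylsilyloxy)furan
Conditions: Et3N (1.3 equiv), TMSOTf (1.1 equiv), Et2O, 0 °C to rt; filtration under argon, distillation
Reagents that add atoms: trimethylsilyl trifluoromethanesulfonate, C[Si](C)(C)OS(=O)(=O)C(F)(F)F
Why: Soft enolisation: O-silylation of the lactone carbonyl makes the γ-hydrogens acidic enough for Et3N, and the aromatic 2-silyloxyfuran results (silyl dienol ether formation from a butenolide); no stereocentre is involved.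

Step 2
Reactants: 2 3-methyl-2-(trimethylsilyloxy)furan; 3 1,4-benzoquinone
Product: 6 (3R,3aR,8bR)-7-hydroxy-3-methyl-3a,8b-dihydrofuro[3,2-b][1]benzofuran-2(3H)-one, via silylated hydroquinone butenolide 4 (not isolated), via silylated lactone 5 (not isolated)
Conditions: (S)-3,3-diphenyl-1-(2-methylphenyl)tetrahydro-1H,3H-pyrrolo[1,2-c][1,3,2]oxazaborole (20 mol%), Tf2NH (18 mol%), Ph3PO (25 mol%), CH2Cl2, −78 to −20 °C, 2 (1.2 equiv) added slowly; then DBU (0.5 equiv), 0 °C to rt, argon; aq. citric acid work-up
Reagents that add atoms: none
Why: Proposed new method: the N-protonated oxazaborolidine binds one carbonyl oxygen of 3 at boron while the neighbouring ring C–H leans on the catalyst oxygen, the two-point hold known from enantioselective Diels–Alder reactions of simple quinones, so one face of the activated enone unit is covered by the B-aryl group and furan C5 of 2 adds to the β-carbon from the open face in a compact endo-like array (vinylogous Mukaiyama–Michael addition; closest known types are the racemic furofuran annulation of quinones with 2-silyloxyfurans and the Michael addition of silyl ketene acetals to enones under the same class of boron cation). Silicon moves to the quinone oxygen, Ph3PO keeping free silyl cation and with it the racemic channel low, and enolisation gives the aryl silyl ether 4. Because the quinone carbon ends up aromatic, the only centre made in this C–C bond formation is the butenolide γ-carbon C8b, and it is the one centre set by the catalyst. The free ortho hydroxyl then adds to the butenolide β-carbon in a 5-exo-trig oxa-Michael closure of the dihydrofuran ring; a trans-fused bicyclo[3.3.0] frame is out of reach, so C3a is fixed cis to C8b by the substrate. C3 arises by protonation of the lactone enol and may come out as either epimer (5), so DBU is added to equilibrate it through the enolate to the more stable arrangement with methyl on the convex face, trans to O4, before the silyl ether is hydrolysed to 6. The step needs enantioface selection at furan C5 (catalyst), which regiochemistry cannot complicate since all four ring CH carbons of 3 are equivalent, and it needs ring closure to be complete before base is added, because the γ-hydrogen of uncyclised 4 is acidic and its removal would racemise the centre from which the other two are derived.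

Step 3
Reactants: 6 (3R,3aR,8bR)-7-hydroxy-3-methyl-3a,8b-dihydrofuro[3,2-b][1]benzofuran-2(3H)-one
Product: 7 (2R)-2-[(2S)-5-hydroxy-2,3-dihydro-1-benzofuran-2-yl]propanoic acid
Conditions: H2 (1 atm), 10% Pd/C, EtOAc–MeOH, rt
Reagents that add atoms: none
Why: Hydrogenolysis of a benzylic carboxylate C–O bond (the benzyl ester cleavage type), assisted by the ortho ring oxygen; C8b becomes the C3 methylene, while C2 and the α-carbon are untouched under neutral conditions that avoid ionisation at the benzylic carbon and aromatisation to a benzofuran.

Step 4
Reactants: 7 (2R)-2-[(2S)-5-hydroxy-2,3-dihydro-1-benzofuran-2-yl]propanoic acid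
Product: 8 (2S)-2-[(2S)-1-hydroxypropan-2-yl]-2,3-dihydro-1-benzofuran-5-ol
Conditions: BH3·THF (3 equiv), THF, 0 °C to rt; H2O quench
Reagents that add atoms: none
Why: Chemoselective borane reduction of a carboxylic acid through its acyloxyborane; the phenol only consumes hydride as a borate ester cleaved on work-up, and the non-basic medium leaves the α-centre intact and cannot trigger β-elimination of O1 (the descriptor at C1' changes from R to S only because the priorities change).

Step 5
Reactants: 8 (2S)-2-[(2S)-1-hydroxypropan-2-yl]-2,3-dihydro-1-benzofuran-5-ol
Product: 9 (2S)-2-[(2S)-1-hydroxypropan-2-yl]-2,3-dihydro-1-benzofuran-5-yl trifluoromethanesulfonate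
Conditions: PhNTf2 (1.05 equiv), K2CO3 (2 equiv), MeCN, rt
Reagents that add atoms: N-phenylbis(trifluoromethanesulfonimide), O=S(=O)(N(c1ccccc1)S(=O)(=O)C(F)(F)F)C(F)(F)F
Why: Carbonate deprotonates only the phenol (pKa about 10), and only the phenoxide attacks the mild sulfonyl donor, so the primary alcohol stays free (chemoselective aryl triflate formation with an N-aryl triflimide).

Step 6
Reactants: 9 (2S)-2-[(2S)-1-hydroxypropan-2-yl]-2,3-dihydro-1-benzofuran-5-yl trifluoromethanesulfonate; 10 tert-butyl acrylate
Product: 11 tert-butyl (2E)-3-{(2S)-2-[(2S)-1-hydroxypropan-2-yl]-2,3-dihydro-1-benzofuran-5-yl}prop-2-enoate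
Conditions: Pd(OAc)2 (5 mol%), Ph2P(CH2)3PPh2 (6 mol%), Et3N (2.5 equiv), DMF, 80 °C, 10 (3 equiv)
Reagents that add atoms: none
Why: Mizoroki–Heck reaction: oxidative addition of the aryl triflate to zerovalent palladium formed in the flask, syn carbopalladation of the acrylate at its β-carbon and syn β-hydride elimination give the (E)-cinnamate; the free alcohol and both stereocentres are spectators.

Step 7
Reactants: 11 tert-butyl (2E)-3-{(2S)-2-[(2S)-1-hydroxypropan-2-yl]-2,3-dihydro-1-benzofuran-5-yl}prop-2-enoate; 12 p-coumaric acid, (2E)-3-(4-hydroxyphenyl)prop-2-enoic acid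
Product: 13 tert-butyl (2E)-3-[(2S)-2-{(2S)-1-[(2E)-3-(4-hydroxyphenyl)prop-2-enoyloxy]propan-2-yl}-2,3-dihydro-1-benzofuran-5-yl]prop-2-enoate
Conditions: PPh3 (1.4 equiv), DIAD (1.4 equiv), 12 (1.4 equiv), THF, 0 °C to rt
Reagents that add atoms: none
Why: Mitsunobu esterification: the betaine deprotonates the carboxylic acid (pKa about 4.5) in preference to the phenol (pKa about 10), and the carboxylate displaces the alkoxyphosphonium at the primary carbon, which is not a stereocentre, so no phenol protection is needed.

Step 8
Reactants: 13 tert-butyl (2E)-3-[(2S)-2-{(2S)-1-[(2E)-3-(4-hydroxyphenyl)prop-2-enoyloxy]propan-2-yl}-2,3-dihydro-1-benzofuran-5-yl]prop-2-enoate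
Product: 14 (2E)-3-[(2S)-2-{(2S)-1-[(2E)-3-(4-hydroxyphenyl)prop-2-enoyloxy]propan-2-yl}-2,3-dihydro-1-benzofuran-5-yl]prop-2-enoic acid
Conditions: TFA/CH2Cl2 (1:4), 0 °C to rt
Reagents that add atoms: none
Why: Acidolysis of the tert-butyl ester by alkyl–oxygen cleavage with loss of isobutene; the primary coumarate ester, the aryl alkyl ether and both (E)-alkenes are stable to cold TFA, so the acid is freed without hydrolytic or reductive conditions.

## Compound list

1 | 3-methylfuran-2(5H)-one | CC1=CCOC1=O | starting material
2 | 3-methyl-2-(trimethylsilyloxy)furan | Cc1ccoc1O[Si](C)(C)C | intermediate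
3 | 1,4-benzoquinone | O=C1C=CC(=O)C=C1 | starting material
4 | (5S)-5-[2-hydroxy-5-(trimethylsilyloxy)phenyl]-3-methylfuran-2(5H)-one | CC1=C[C@@H](c2cc(O[Si](C)(C)C)ccc2O)OC1=O | intermediate
5 | (3aR,8bR)-3-methyl-7-(trimethylsilyloxy)-3a,8b-dihydrofuro[3,2-b][1]benzofuran-2(3H)-one (C3 epimers, converging on 3R) | CC1[C@H]2Oc3ccc(O[Si](C)(C)C)cc3[C@H]2OC1=O | intermediate
6 | (3R,3aR,8bR)-7-hydroxy-3-methyl-3a,8b-dihydrofuro[3,2-b][1]benzofuran-2(3H)-one | C[C@@H]1[C@H]2Oc3ccc(O)cc3[C@H]2OC1=O | intermediate
7 | (2R)-2-[(2S)-5-hydroxy-2,3-dihydro-1-benzofuran-2-yl]propanoic acid | C[C@@H](C(=O)O)[C@@H]1Cc2cc(O)ccc2O1 | intermediate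
8 | (2S)-2-[(2S)-1-hydroxypropan-2-yl]-2,3-dihydro-1-benzofuran-5-ol | C[C@@H](CO)[C@@H]1Cc2cc(O)ccc2O1 | intermediate
9 | (2S)-2-[(2S)-1-hydroxypropan-2-yl]-2,3-dihydro-1-benzofuran-5-yl trifluoromethanesulfonate | C[C@@H](CO)[C@@H]1Cc2cc(OS(=O)(=O)C(F)(F)F)ccc2O1 | intermediate
10 | tert-butyl acrylate | C=CC(=O)OC(C)(C)C | starting material
11 | tert-butyl (2E)-3-{(2S)-2-[(2S)-1-hydroxypropan-2-yl]-2,3-dihydro-1-benzofuran-5-yl}prop-2-enoate | C[C@@H](CO)[C@@H]1Cc2cc(/C=C/C(=O)OC(C)(C)C)ccc2O1 | intermediate
12 | p-coumaric acid, (2E)-3-(4-hydroxyphenyl)prop-2-enoic acid | O=C(O)/C=C/c1ccc(O)cc1 | starting material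
13 | tert-butyl (2E)-3-[(2S)-2-{(2S)-1-[(2E)-3-(4-hydroxyphenyl)prop-2-enoyloxy]propan-2-yl}-2,3-dihydro-1-benzofuran-5-yl]prop-2-enoate | C[C@@H](COC(=O)/C=C/c1ccc(O)cc1)[C@@H]1Cc2cc(/C=C/C(=O)OC(C)(C)C)ccc2O1 | intermediate
14 | (2E)-3-[(2S)-2-{(2S)-1-[(2E)-3-(4-hydroxyphenyl)prop-2-enoyloxy]propan-2-yl}-2,3-dihydro-1-benzofuran-5-yl]prop-2-enoic acid (CNP0224846.1) | C[C@@H](COC(=O)/C=C/c1ccc(O)cc1)[C@@H]1Cc2cc(/C=C/C(=O)O)ccc2O1 | target

## Step count and risks

Total steps: 8. Longest linear sequence: 8 (1 to 14; compounds 3, 10 and 12 are purchased).

**Risk at step 2 (key step, proposed new method).** Four things can go wrong.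
- Face selection at furan C5 may be poor, because silyl-cation catalysis offers a racemic channel and the binding of unsubstituted 3 to the boron cation may be less ordered than that of substituted quinones.
- Electron transfer between 3 and the electron-rich hydroquinone intermediates may consume material.
- The base treatment may reopen the dihydrofuran ring by retro-oxa-Michael reaction and racemise the γ-carbon, or may leave C3 incompletely equilibrated.
- Acid may ionise the benzylic C–O bond of the product with aromatisation to a benzofuran.

The fallback uses known chemistry and keeps the disconnection. It sets out from 2 and 3. The annulation is run with catalytic TMSOTf in CH2Cl2 at −78 °C followed by the same DBU treatment and work-up, which should give racemic 7-hydroxy-3-methyl-3a,8b-dihydrofuro[3,2-b][1]benzofuran-2(3H)-one F1. Hydrogenolysis as in step 3 gives racemic 2-(5-hydroxy-2,3-dihydro-1-benzofuran-2-yl)propanoic acid F2. This is resolved classically by crystallising its 1-phenylethylammonium salt F3 from an alcohol solvent; which antipode of the base gives the less soluble salt with 7 would have to be found by trial. Acidification returns the route at 7. The price is half of the material and one extra operation.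

**Risk at step 5.** Sulfonylation of the aliphatic hydroxyl, or double sulfonylation, may compete if the phenoxide is slow to react. The fallback removes the alcohol from the problem by changing the order. It sets out from 6, whose phenol is triflated under the same conditions to the lactone aryl triflate (3R,3aR,8bR)-3-methyl-2-oxo-2,3,3a,8b-tetrahydrofuro[3,2-b][1]benzofuran-7-yl trifluoromethanesulfonate F4. Neutral hydrogenolysis over Pd/C, which aryl triflates survive in the absence of base, opens the lactone to (2R)-2-[(2S)-5-(trifluoromethanesulfonyloxy)-2,3-dihydro-1-benzofuran-2-yl]propanoic acid F5. Borane reduction as in step 4 rejoins the route at 9.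

**Risk at step 7.** Alkylation of a phenol oxygen in place of the carboxylate, with oligomer formation, or sluggish displacement at the β-branched carbon may occur. The fallback switches from carboxylate alkylation to acylation with a protected acid. It sets out from 12 and 11.
- Acid 12 is silylated on both oxygens (TBSCl, imidazole, DMF) to tert-butyldimethylsilyl (2E)-3-[4-(tert-butyldimethylsilyloxy)phenyl]prop-2-enoate F6.
- The silyl ester is cleaved (K2CO3, aqueous MeOH–THF) to (2E)-3-[4-(tert-butyldimethylsilyloxy)phenyl]prop-2-enoic acid F7.
- Carbodiimide coupling with 11 (EDC·HCl, DMAP, CH2Cl2, Steglich esterification) gives the silyl-protected diester tert-butyl (2E)-3-[(2S)-2-{(2S)-1-[(2E)-3-(4-(tert-butyldimethylsilyloxy)phenyl)prop-2-enoyloxy]propan-2-yl}-2,3-dihydro-1-benzofuran-5-yl]prop-2-enoate F8.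
- Fluoride buffered with acetic acid (TBAF, AcOH, THF, 0 °C) frees the phenol and returns the route at 13.

**Risk at step 8.** The tert-butyl cation may be captured by the electron-rich phenol or dihydrobenzofuran rings, and acid may cause E/Z drift of the hydroxycinnamate. A cation scavenger is the first remedy. The fallback avoids the tert-butyl ester altogether. It sets out from 9, which is esterified with 12 under the conditions of step 7 to (2S)-2-[(2S)-5-(trifluoromethanesulfonyloxy)-2,3-dihydro-1-benzofuran-2-yl]propyl (2E)-3-(4-hydroxyphenyl)prop-2-enoate F9. A Heck reaction of F9 with acrylic acid itself (Pd(OAc)2, Ph2P(CH2)3PPh2, Et3N, DMF, 80 °C) then arrives at 14 directly, one step shorter. Its cost is a last step run on a substrate that carries a free phenol and a second, less reactive alkene.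

## Further compounds

F1 | step 2 | racemic (3R,3aR,8bR)-7-hydroxy-3-methyl-3a,8b-dihydrofuro[3,2-b][1]benzofuran-2(3H)-one (6 with its antipode) | C[C@@H]1[C@H]2Oc3ccc(O)cc3[C@H]2OC1=O.C[C@H]1[C@@H]2Oc3ccc(O)cc3[C@@H]2OC1=O
F2 | step 2 | racemic (2R)-2-[(2S)-5-hydroxy-2,3-dihydro-1-benzofuran-2-yl]propanoic acid (7 with its antipode) | C[C@@H](C(=O)O)[C@@H]1Cc2cc(O)ccc2O1.C[C@H](C(=O)O)[C@H]1Cc2cc(O)ccc2O1
F3 | step 2 | 1-phenylethylammonium (2R)-2-[(2S)-5-hydroxy-2,3-dihydro-1-benzofuran-2-yl]propanoate (the base is a single enantiomer, written and drawn without its configuration) | C[C@@H](C(=O)[O-])[C@@H]1Cc2cc(O)ccc2O1.CC([NH3+])c1ccccc1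
F4 | step 5 | (3R,3aR,8bR)-3-methyl-2-oxo-2,3,3a,8b-tetrahydrofuro[3,2-b][1]benzofuran-7-yl trifluoromethanesulfonate | C[C@@H]1[C@H]2Oc3ccc(OS(=O)(=O)C(F)(F)F)cc3[C@H]2OC1=O
F5 | step 5 | (2R)-2-[(2S)-5-(trifluoromethanesulfonyloxy)-2,3-dihydro-1-benzofuran-2-yl]propanoic acid | C[C@@H](C(=O)O)[C@@H]1Cc2cc(OS(=O)(=O)C(F)(F)F)ccc2O1
F6 | step 7 | tert-butyldimethylsilyl (2E)-3-[4-(tert-butyldimethylsilyloxy)phenyl]prop-2-enoate | CC(C)(C)[Si](C)(C)OC(=O)/C=C/c1ccc(O[Si](C)(C)C(C)(C)C)cc1
F7 | step 7 | (2E)-3-[4-(tert-butyldimethylsilyloxy)phenyl]prop-2-enoic acid | CC(C)(C)[Si](C)(C)Oc1ccc(/C=C/C(=O)O)cc1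
F8 | step 7 | tert-butyl (2E)-3-[(2S)-2-{(2S)-1-[(2E)-3-(4-(tert-butyldimethylsilyloxy)phenyl)prop-2-enoyloxy]propan-2-yl}-2,3-dihydro-1-benzofuran-5-yl]prop-2-enoate | C[C@@H](COC(=O)/C=C/c1ccc(O[Si](C)(C)C(C)(C)C)cc1)[C@@H]1Cc2cc(/C=C/C(=O)OC(C)(C)C)ccc2O1
F9 | step 8 | (2S)-2-[(2S)-5-(trifluoromethanesulfonyloxy)-2,3-dihydro-1-benzofuran-2-yl]propyl (2E)-3-(4-hydroxyphenyl)prop-2-enoate | C[C@@H](COC(=O)/C=C/c1ccc(O)cc1)[C@@H]1Cc2cc(OS(=O)(=O)C(F)(F)F)ccc2O1
A1 | alternative 1 | tert-butyl(dimethyl){[(2S,3S)-2-methyl-3-{[(triethylsilyl)ethynyl]oxy}hex-5-yn-1-yl]oxy}silane | C[C@@H](CO[Si](C)(C)C(C)(C)C)[C@H](CC#C)OC#C[Si](CC)(CC)CC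
A2 | alternative 1 | 3,3-diethoxyprop-1-yne | C#CC(OCC)OCC
A3 | alternative 1 | tert-butyl{(2S)-2-[(2S)-5-(diethoxymethyl)-7-(triethylsilyl)-2,3-dihydro-1-benzofuran-2-yl]propoxy}dimethylsilane | C[C@@H](CO[Si](C)(C)C(C)(C)C)[C@@H]1Cc2cc(C(OCC)OCC)cc([Si](CC)(CC)CC)c2O1
A4 | alternative 2 | N'-[(E)-(5-bromo-2-{[(2R)-3-(tert-butyldimethylsilyloxy)-2-methylpropyl]oxy}phenyl)methylidene]-4-methylbenzenesulfonohydrazide | C[C@@H](CO[Si](C)(C)C(C)(C)C)COc1ccc(Br)cc1/C=N/NS(=O)(=O)c1ccc(C)cc1
A5 | alternative 2 | {(2S)-2-[(2S)-5-bromo-2,3-dihydro-1-benzofuran-2-yl]propoxy}(tert-butyl)dimethylsilane | C[C@@H](CO[Si](C)(C)C(C)(C)C)[C@@H]1Cc2cc(Br)ccc2O1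
A6 | alternative 3 | (3S)-3-[(2S)-1-(tert-butyldimethylsilyloxy)propan-2-yl]-3,4-dihydro-1H-isochromen-1-one | C[C@@H](CO[Si](C)(C)C(C)(C)C)[C@@H]1Cc2ccccc2C(=O)O1
A7 | alternative 3 | tert-butyl{(2S)-2-[(2S)-2,3-dihydro-1-benzofuran-2-yl]propoxy}dimethylsilane | C[C@@H](CO[Si](C)(C)C(C)(C)C)[C@@H]1Cc2ccccc2O1
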